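Take the substrate charge as the unit, with one side product A counting as two. Free catalyst opens substrate to open intermediate. That intermediate then falls to side product B by itself, joins a further substrate to give side product A, or passes through second catalyst and reagent to target.

| flask | substrate | reagent | free catalyst | second catalyst | remark | time |
|---|---|---|---|---|---|---|
| maple | 20 mM | 20 mM | 0.40 mM | 0.50 mM | run made earlier |  |
| oak | 20 mM | 20 mM | 0.56 mM | 0.50 mM | run made earlier |  |
| ash | 20 mM | 20 mM | 0.88 mM | 0.50 mM | run made earlier |  |
| Saturday's | 20 mM | 20.0 mM | 0.40 mM | 0.50 mM | everything together at the start | 2.0 min |
| Wednesday's | 20 mM (fed, over 80 s) | 20.0 mM | 0.40 mM | 0.50 mM | all else is in the flask from the start; the feed brings no volume worth counting | 2.0 min |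
| Friday's | 20 mM | 20.0 mM (fed, over 80 s) | 0.40 mM | 0.50 mM | all else is in the flask from the start; the feed brings no volume worth counting | 2.0 min |

- maple (time / s: side product B / %, target / %): 15.0: 44, 5; 40.0: 68, 5; 80.0: 73, 9; 120: 75, 7
- oak (time / min: side product B / %, target / %): 0.667: 67, 6; 1.33: 75, 9; 2.00: 74, 12; 2.50: 74, 11
- ash (time / min: side product B / %, target / %): 0.667: 70, 9; 1.33: 76, 9; 2.00: 76, 7; 2.50: 72, 10

(each reading ± 1.5 percentage points)

- percentages count the substrate that a species holds: one side product A counts as two
- target is meant together with its idle complex
- steps under discussion: substrate + free catalyst <-> free catalyst + open intermediate; second catalyst + open intermediate <-> catalyst intermediate; reagent + catalyst intermediate -> second catalyst + target; substrate + open intermediate -> side product A; second catalyst + target <-> idle complex; open intermediate -> side product B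

- the flask that comes out highest in amount of side product B, in percent of the substrate charged; "all alike" if 1.5 percentage points covers them all (Saturday's / Wednesday's / Friday's / all alike)
- amount of side product B at the end, in percent of the substrate charged, Saturday's
- amount of side product B at the end, in percent of the substrate charged, Wednesday's
- amount of side product B at the end, in percent of the substrate charged, Friday's

Start from the maple run, which has Saturday's recipe. Its last reading leaves 18.0% for side product A, a side ratio, A over B, of 0.240. Its first reading of side product B, treating the pool as pseudo-first-order, reads as a time constant of 17.0 s. Freeze that constant: at 40 s the oak and ash runs read 67% and 70%, beside maple's 68%.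

Under a steady feed the pool holds feed rate times time constant, so define the standing fraction, time constant over feed time: 21.2%. Averaged over its own turnover, a first-order pool charged at once stands at 0.5 of the charge. Scale the side ratio accordingly, and Wednesday's gets 0.102.

Now bound Wednesday's side product B. Above stands 93.0%, with no side product A; below stands maple's 75%, since the standing fraction is less than 0.5. Tighten both. Subtract the reckoned 2.01% still unconverted at the asked time and divide by one plus the ratio. Target at maple's 7% gives 82.6%, and at oak's 12% gives 78.0%.

The forecast names Wednesday's, with 75%, 80% and 76% for Saturday's, Wednesday's and Friday's, and says of Friday's that “Feeding reagent only trims target slightly”. Its Wednesday figure lies inside my bracket.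

The flasks give 73.7%, 81.1% and 79.0%. Wednesday's comes highest and inside the bracket, leading Friday's by 2 percentage points against a margin of 1.5 points.

    substrate + free catalyst ⇌ free catalyst + open intermediate (K = 0.380, k = 560 /M/s)
    second catalyst + open intermediate ⇌ catalyst intermediate (K = 93.0 /M, k = 390 /M/s)
    reagent + catalyst intermediate → second catalyst + target (k = 48.0 /M/s)
    substrate + open intermediate → side product A (k = 3.90 /M/s)
    second catalyst + target ⇌ idle complex (K = 11.0 /M, k = 4.30 /M/s)
    open intermediate → side product B (k = 0.250 /s)

At the end of the feed, 1.33 min, Wednesday's held 20.1% as substrate and open intermediate, against the standing fraction of 21.2%. Now take Wednesday's flask with 80 mM of substrate. Keep the standing fraction, and multiply the side ratio by 4.00, the ratio of the two charges: it becomes 0.407. With that flask's target of 7.35% and substrate left of 1.01%, side product B reckons to 65.1%. The flask gives 70.5%.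

The readings stem from a simulated flask from invented constants; the scatter is artificial.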